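Remark on the structure: the stereocentre is (R) (OAc > CH2Ar > C11H23 > H). Locants used below: arene C1 (side chain), C3 (OH), C5 (OMe); side chain C1' (ArCH2), C2' (CHOAc), C3'–C13' (undecyl). Compounds 1 and 5 are taken as the commercial starting materials.

## The problem

The target 13 is a 5-alkylresorcinol whose two meta oxygens are different (C3–OH, C5–OMe) and whose chain carries one stereocentre, C2' (R), as a secondary acetate. C2' lies between two methylene groups (C1'H2–aryl and C3'H2–alkyl), so a ketone at C2' offers a small-molecule reductant no steric or electronic bias. The centre must therefore be made while its two neighbours still differ, and as the only stereocentre it cannot be controlled by another. Any route through a symmetrical resorcinol or symmetrical 3,5-dioxygenated aryl halide meets a statistical mono-alkylation or mono-dealkylation, so the arene should arrive with its two oxygens already different. The acetate must sit on the secondary alcohol and not on the more acidic phenol, and it survives neither hydroxide, alkoxide nor organometallic reagents, so it belongs at the end. Precursors in which C2' is β to a carbonyl can lose the centre by retro-aldol cleavage or β-elimination, although the centre is never α to a carbonyl and cannot epimerise. The feature that opens the way is that oxygen stands on every second carbon: C5 (OMe), C3 (OH), C1 (chain attachment, deoxygenated) and C2' (OAc), which makes the benzene ring the aldol-closed, decarboxylated tetraketide of a 3-hydroxytetradecanoyl unit. Its segment C3(OH)–C4–C5(OMe)–C6 maps atom for atom on C6–C5–C4–C3 of 4-methoxy-6-methyl-2H-pyran-2-one 5 (ring oxygen → C3–OH, methoxy → C5–OMe), with arene C2 and C1 as a CH2–C(=O) unit on the methyl group of 5, so a pyranone ring can be turned into the benzene ring by opening and re-closure with loss of its carbonyl carbon as carbon dioxide.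

## Retrosynthesis

**13 ⇒ 11.** The acetyl C–O bond at C2' is cut. The acetate goes on last because every way of making the ring uses base that would cleave it, or eliminate it while C2' is β to a ketone. The precursor, diol 11, has no ester. The forward step must acylate the alcohol and leave the phenol free; this is done by acetylating both (12) and removing the aryl acetate, an activated ester, by aminolysis in the same flask.

**11 ⇒ 7 (key disconnection, through 10, 9 and 8).** The arene bond C1–C6 is cut, a carboxyl group is put back on C6 (benzoate 9), and the chain 8 is closed between that carboxyl and the C3 oxygen to the pyranone 7. Compared with the neighbouring cuts (aryl–C1' or C1'–C2' bonds next to an existing arene), this one removes the arene altogether and with it the problem of telling the two oxygens apart. In 7 one oxygen is a methyl ether and the other a lactone oxygen, different from the day 5 is bought. Compound 7 is a ketone on a commercial heterocycle, so it is much simpler than 11. The forward reaction needs hydroxide to open the lactone without displacing the methoxy group, aldol closure (not Claisen closure) of 8, loss of carbon dioxide from 9, and survival of the β-silyloxy ketone until the ring is aromatic.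

**7 ⇒ 5 + 4 (through 6).** The bond between the pyranone CH2 and the ketone carbon is cut, which corresponds to acylation of the lithiated methyl group of 5 (anion 6) by Weinreb amide 4. The neighbouring cut, between the ketone carbon and the CH2 next to C2' or an aldol at C2', would create the stereocentre without control. This cut leaves the centre in a fragment where it is β to a carboxyl derivative. The forward reaction needs C-acylation at the exocyclic carbon and no β-elimination in 4.

**4 ⇒ 3 ⇒ 2 ⇒ 1.** These are functional-group changes only (amide from ester, silyl ether from alcohol), then the C–H bond at the carbinol carbon is cut back to β-keto ester 1. Here the two neighbours of the future C2' differ as much as they ever will (CH2CO2Me, which chelates the metal, against undecyl), so a Noyori hydrogenation sets the centre by catalyst control. Hydroxy ester 2 is itself an article of commerce, so step 1 could be omitted; it is kept to show where the stereocentre is set.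

## Roads not taken

**Alternative 1:** the most obvious cut, arene C1–C1'. Copper-catalysed opening (CuI) of (2R)-2-undecyloxirane A1 at its terminal carbon by the aryl Grignard reagent A2 would give alcohol A3; acetylation and hydrogenolysis of the benzyl ether would then give 13. Both halves carry their difficulty unsolved. A2 needs an arene in which the two meta oxygens have already been differentiated and one protected, which is a statistical operation on a symmetrical precursor. A1 needs a hydrolytic kinetic resolution with a chiral (salen)Co(OAc) catalyst, which by its nature delivers at most half of the racemate. With epoxide formation, resolution, aryl ether formation, coupling, acetylation and deprotection it is no shorter than the six steps chosen, and two of its operations are protecting-group handling on the phenol, which the chosen plan does not need.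

**Alternative 2:** no skeletal cut; the C2'–O bond and the stereocentre are made together by dynamic kinetic resolution. The racemic diol A4, a lipase (whichever of a panel favours the (R)-alcohol), a ruthenium racemisation catalyst such as RuCl(CO)2(η5-C5Ph5) and an enol acetate as acyl donor would in principle give 13 in one stereoconvergent step that is also chemoselective for the aliphatic hydroxyl. The empirical size rule for lipases requires one carbinol substituent small enough for the narrow pocket of the active site (about ethyl). Here both neighbours (C1'H2–aryl and the C3' chain) are large, so acylation should be slow and poorly selective for either enantiomer. The free phenol is also likely to bind the ruthenium alkoxide that carries the racemisation. A4 would still need an arene synthesis with the oxygen problem open.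

**Alternative 3:** the two ring bonds of the classical 5-alkylresorcinol synthesis. Michael addition of a malonic ester to enone A5, Claisen ring closure and decarboxylation would give the 5-substituted cyclohexane-1,3-dione A6. Conversion to its methyl enol ether and dehydrogenation (I2 in MeOH, or Pd(OCOCF3)2 under O2) would give 10. The ring arrives two hydrogens short of aromatic, so an oxidation must be carried out on a product that is an electron-rich resorcinol ether, open to ring iodination or over-oxidation, and mono- against di-methyl ether formation must be balanced. A5 also needs two more steps from 3 (reduction to the aldehyde and olefination). The pyranone 5 is already at the oxidation level of the arene and already carries the methyl ether.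

Key step: step 5

## Route

**Step 1**
Reactants: 1 methyl 3-oxotetradecanoate
Product: 2 methyl (3R)-3-hydroxytetradecanoate
Conditions: H2 (50 bar), RuCl2[(R)-BINAP] (0.1 mol %), MeOH, 50 °C
Reagents that add atoms: none
Why: Noyori asymmetric hydrogenation of a β-keto ester; ketone and ester carbonyl chelate the ruthenium, and the (R)-BINAP complex should deliver hydride to the face that gives the (R)-alcohol, as it does for simple 3-oxoalkanoates, the undecyl chain lying outside the chelate.

**Step 2**
Reactants: 2 methyl (3R)-3-hydroxytetradecanoate
Product: 3 methyl (3R)-3-[(tert-butyldimethylsilyl)oxy]tetradecanoate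
Conditions: TBSCl, imidazole, DMF, rt
Reagents that add atoms: tert-butyldimethylsilyl chloride, CC(C)(C)[Si](C)(C)Cl
Why: Standard silylation of a secondary alcohol; the silyl ether blocks alkoxide formation and hence retro-aldol cleavage in steps 3 to 5 and is a poor leaving group for β-elimination; the stereocentre is not touched.

**Step 3**
Reactants: 3 methyl (3R)-3-[(tert-butyldimethylsilyl)oxy]tetradecanoate
Product: 4 (3R)-3-[(tert-butyldimethylsilyl)oxy]-N-methoxy-N-methyltetradecanamide
Conditions: MeNH(OMe)·HCl, iPrMgCl, THF, −20 to 0 °C
Reagents that add atoms: N,O-dimethylhydroxylamine hydrochloride, CNOC.Cl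
Why: Direct aminolysis of the methyl ester by the magnesium amide ClMgN(OMe)Me (Weinreb amide formation); the amide is nucleophilic but weakly basic at this temperature, so the β-silyloxy ester should not enolise or eliminate.

**Step 4**
Reactants: 5 4-methoxy-6-methyl-2H-pyran-2-one; 4 (3R)-3-[(tert-butyldimethylsilyl)oxy]-N-methoxy-N-methyltetradecanamide
Product: 7 6-[(4R)-4-[(tert-butyldimethylsilyl)oxy]-2-oxopentadecyl]-4-methoxy-2H-pyran-2-one, via lithiated pyranone 6 (not isolated)
Conditions: LiN(iPr)2 (2.2 equiv), 5 (2.2 equiv), THF, −78 °C; then 4, −78 to −40 °C; aq. NH4Cl
Reagents that add atoms: none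
Why: Claisen-type C-acylation of a vinylogous ester enolate: LiN(iPr)2 removes a proton from the 6-methyl group of 5 (its γ-position), and anion 6 adds through that exocyclic carbon to the Weinreb amide, whose chelated tetrahedral adduct holds until work-up and so keeps the acidic product from quenching the anion; the stereocentre is not involved.

**Step 5**
Reactants: 7 6-[(4R)-4-[(tert-butyldimethylsilyl)oxy]-2-oxopentadecyl]-4-methoxy-2H-pyran-2-one
Product: 11 3-[(2R)-2-hydroxytridecyl]-5-methoxyphenol, via ring-opened carboxylate 8 (not isolated), via benzoate 9 (not isolated), via silyl ether phenol 10 (not isolated)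
Conditions: KOH (2 M), MeOH–H2O (1:1), Ar, 60 °C, then 110 °C (sealed vessel); then HCl to pH 1, 40 °C
Reagents that add atoms: none
Why: This is the base-induced conversion of a 6-(2-oxoalkyl)-4-methoxy-2-pyranone into a resorcinol monomethyl ether, the laboratory counterpart of the aldol closure of a tetraketide and a reaction type known for this class of pyranones. Hydroxide adds to the lactone carbonyl C2 and the ring opens to carboxylate 8, in which the former ring oxygen stays on the former C6 as a ketone and later becomes the phenol oxygen. Deprotonation of the CH2 between the enol-ether carbon and that ketone gives an anion delocalised to the carbon α to the carboxylate (former pyranone C3), which adds to the side-chain ketone in a 6-exo-trig aldol closure, the only ring formed; loss of water and enolisation give benzoate 9. The carboxyl of 9 stands para to the phenoxide, ortho to the methoxy group and between two ortho substituents, so ipso-protonation and loss of carbon dioxide should follow at the higher temperature to give 10, and the acid then removes the silyl ether. No stereocentre is created; the existing one is never α to a carbonyl and is β to one only until the ring is aromatic. The step needs aldol and not Claisen closure, which opening by hydroxide secures because a carboxylate cannot act as acyl acceptor. It needs retention of the methyl ether, which the methanolic medium makes safe because exchange at the vinylogous carbonate carbon is degenerate. It needs survival of the β-silyloxy ketone, which the silyl group protects against retro-aldol cleavage and the enolate state of the 1,3-dicarbonyl unit protects against β-elimination.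

**Step 6**
Reactants: 11 3-[(2R)-2-hydroxytridecyl]-5-methoxyphenol
Product: 13 (2R)-1-(3-hydroxy-5-methoxyphenyl)tridecan-2-yl acetate, via diacetate 12 (not isolated)
Conditions: Ac2O (2.5 equiv), pyridine, DMAP (cat.), CH2Cl2, rt; then pyrrolidine (4 equiv), 0 °C to rt
Reagents that add atoms: acetic anhydride, CC(=O)OC(C)=O
Why: Exhaustive acetylation with nucleophilic catalysis, then aminolysis in the same flask: the aryl acetate of 12 is an activated ester (phenoxide leaving group) and should be cleaved by the secondary amine, whereas the secondary alkyl acetate is inert to it; acylation is at oxygen, so C2' keeps its configuration.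

## Compound list

1 | methyl 3-oxotetradecanoate | CCCCCCCCCCCC(=O)CC(=O)OC | starting material
2 | methyl (3R)-3-hydroxytetradecanoate | CCCCCCCCCCC[C@H](CC(=O)OC)O | intermediate
3 | methyl (3R)-3-[(tert-butyldimethylsilyl)oxy]tetradecanoate | CCCCCCCCCCC[C@H](CC(=O)OC)O[Si](C)(C)C(C)(C)C | intermediate
4 | (3R)-3-[(tert-butyldimethylsilyl)oxy]-N-methoxy-N-methyltetradecanamide | CCCCCCCCCCC[C@H](CC(=O)N(C)OC)O[Si](C)(C)C(C)(C)C | intermediate
5 | 4-methoxy-6-methyl-2H-pyran-2-one | CC1=CC(OC)=CC(=O)O1 | starting material
6 | lithium (4-methoxy-2-oxo-2H-pyran-6-yl)methanide (lithiated pyranone) | [Li+].[CH2-]C1=CC(OC)=CC(=O)O1 | intermediate (not isolated)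
7 | 6-[(4R)-4-[(tert-butyldimethylsilyl)oxy]-2-oxopentadecyl]-4-methoxy-2H-pyran-2-one | CCCCCCCCCCC[C@H](CC(=O)CC1=CC(OC)=CC(=O)O1)O[Si](C)(C)C(C)(C)C | intermediate
8 | potassium (2E,9R)-9-[(tert-butyldimethylsilyl)oxy]-3-methoxy-5,7-dioxoicos-2-enoate (ring-opened carboxylate) | CCCCCCCCCCC[C@H](CC(=O)CC(=O)C/C(OC)=C\C(=O)[O-])O[Si](C)(C)C(C)(C)C.[K+] | intermediate (not isolated)
9 | potassium 2-[(2R)-2-[(tert-butyldimethylsilyl)oxy]tridecyl]-4-hydroxy-6-methoxybenzoate | CCCCCCCCCCC[C@H](Cc1cc(O)cc(OC)c1C(=O)[O-])O[Si](C)(C)C(C)(C)C.[K+] | intermediate (not isolated)
10 | 3-[(2R)-2-[(tert-butyldimethylsilyl)oxy]tridecyl]-5-methoxyphenol | CCCCCCCCCCC[C@H](Cc1cc(O)cc(OC)c1)O[Si](C)(C)C(C)(C)C | intermediate (not isolated)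
11 | 3-[(2R)-2-hydroxytridecyl]-5-methoxyphenol | CCCCCCCCCCC[C@H](Cc1cc(O)cc(OC)c1)O | intermediate
12 | (2R)-1-[3-(acetyloxy)-5-methoxyphenyl]tridecan-2-yl acetate | CCCCCCCCCCC[C@H](Cc1cc(OC(C)=O)cc(OC)c1)OC(C)=O | intermediate (not isolated)
13 | (2R)-1-(3-hydroxy-5-methoxyphenyl)tridecan-2-yl acetate | CCCCCCCCCCC[C@H](Cc1cc(O)cc(OC)c1)OC(C)=O | target

## Step count and least certain steps

Total: 6 steps. Longest linear sequence: 6 steps (1 → 2 → 3 → 4 → 7 → 11 → 13); 5 enters in step 4.

**Step 5 (key step).** Four processes could spoil it.
- Loss of the silyl group or β-elimination of the silyloxy group before the ring is aromatic, followed by retro-aldol fragmentation. The β-oxygen is activated by the C7 ketone until that point.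
- Displacement of the methoxy group by hydroxide at the vinylogous ester carbon of 7, which would give a symmetrical resorcinol.
- Retro-Claisen cleavage of the 1,3-diketone unit of 8 by hot hydroxide in competition with the aldol closure.
- Incomplete loss of carbon dioxide in the alkaline phase, so that on acidification the liberated alcohol lactonises onto the carboxyl.

Fallback, setting out from 4 and returning at 11: the dianion of 2,2-dimethyl-6-(2-oxopropyl)-4H-1,3-dioxin-4-one F1 (from commercial 2,2,6-trimethyl-4H-1,3-dioxin-4-one with LiN(SiMe3)2 and acetyl chloride; dianion with LiN(iPr)2, THF, −78 °C) would be acylated by 4 to give 6-[(6R)-6-[(tert-butyldimethylsilyl)oxy]-2,4-dioxoheptadecyl]-2,2-dimethyl-4H-1,3-dioxin-4-one F2. Triethylamine in CH2Cl2 at room temperature should close F2 by aldol condensation and dehydration to 5-[(2R)-2-[(tert-butyldimethylsilyl)oxy]tridecyl]-7-hydroxy-2,2-dimethyl-4H-1,3-benzodioxin-4-one F3, in which the phenol ortho to the carbonyl is held in the acetonide and only the para phenol is free. Methylation (MeI, K2CO3, acetone) would give 5-[(2R)-2-[(tert-butyldimethylsilyl)oxy]tridecyl]-7-methoxy-2,2-dimethyl-4H-1,3-benzodioxin-4-one F4. KOH in MeOH–H2O at 120 °C followed by HCl should then remove acetone, carbon dioxide and the silyl group to give 11. This route forms the ring under a tertiary amine instead of hot hydroxide and adds the methyl group only after the ring exists, at the cost of three more steps.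

**Step 4.** The stabilised anion 6 may add too slowly to the amide, so that self-condensation of the lithiated pyranone, lithiation at a ring position or proton transfer takes over. Fallback, setting out from 3 (with 5) and returning at 7: reduction of 3 with iBu2AlH at −78 °C would give (3R)-3-[(tert-butyldimethylsilyl)oxy]tetradecanal F5. Aldol addition of 6 to F5, a well-precedented reaction of this anion with aldehydes, would give 6-[(4R)-4-[(tert-butyldimethylsilyl)oxy]-2-hydroxypentadecyl]-4-methoxy-2H-pyran-2-one F6 as a mixture of epimers at the new carbinol, which is of no consequence. Oxidation with Dess–Martin periodinane would give 7.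

**Step 6.** Aminolysis may not discriminate fully, either leaving aryl acetate or slowly attacking the alkyl acetate on long exposure. Fallback, setting out from 11 and returning at 13: alkylation of the phenoxide only (allyl bromide, K2CO3, acetone) would give (2R)-1-[3-methoxy-5-(prop-2-en-1-yloxy)phenyl]tridecan-2-ol F7. Acetylation (Ac2O, pyridine, DMAP) would give (2R)-1-[3-methoxy-5-(prop-2-en-1-yloxy)phenyl]tridecan-2-yl acetate F8. Removal of the allyl group with Pd(PPh3)4 and morpholine would free the phenol without touching the acetate and give 13.

## Further compounds

F1 | step 5 | 2,2-dimethyl-6-(2-oxopropyl)-4H-1,3-dioxin-4-one | CC(=O)CC1=CC(=O)OC(C)(C)O1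
F2 | step 5 | 6-[(6R)-6-[(tert-butyldimethylsilyl)oxy]-2,4-dioxoheptadecyl]-2,2-dimethyl-4H-1,3-dioxin-4-one | CCCCCCCCCCC[C@H](CC(=O)CC(=O)CC1=CC(=O)OC(C)(C)O1)O[Si](C)(C)C(C)(C)C
F3 | step 5 | 5-[(2R)-2-[(tert-butyldimethylsilyl)oxy]tridecyl]-7-hydroxy-2,2-dimethyl-4H-1,3-benzodioxin-4-one | CCCCCCCCCCC[C@H](Cc1cc(O)cc2OC(C)(C)OC(=O)c12)O[Si](C)(C)C(C)(C)C
F4 | step 5 | 5-[(2R)-2-[(tert-butyldimethylsilyl)oxy]tridecyl]-7-methoxy-2,2-dimethyl-4H-1,3-benzodioxin-4-one | CCCCCCCCCCC[C@H](Cc1cc(OC)cc2OC(C)(C)OC(=O)c12)O[Si](C)(C)C(C)(C)C
F5 | step 4 | (3R)-3-[(tert-butyldimethylsilyl)oxy]tetradecanal | CCCCCCCCCCC[C@H](CC=O)O[Si](C)(C)C(C)(C)C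
F6 | step 4 | 6-[(4R)-4-[(tert-butyldimethylsilyl)oxy]-2-hydroxypentadecyl]-4-methoxy-2H-pyran-2-one (both epimers at the new carbinol) | CCCCCCCCCCC[C@H](CC(O)CC1=CC(OC)=CC(=O)O1)O[Si](C)(C)C(C)(C)C
F7 | step 6 | (2R)-1-[3-methoxy-5-(prop-2-en-1-yloxy)phenyl]tridecan-2-ol | CCCCCCCCCCC[C@H](Cc1cc(OCC=C)cc(OC)c1)O
F8 | step 6 | (2R)-1-[3-methoxy-5-(prop-2-en-1-yloxy)phenyl]tridecan-2-yl acetate | CCCCCCCCCCC[C@H](Cc1cc(OCC=C)cc(OC)c1)OC(C)=O
A1 | alternative 1 | (2R)-2-undecyloxirane | CCCCCCCCCCC[C@@H]1CO1
A2 | alternative 1 | [3-(benzyloxy)-5-methoxyphenyl]magnesium bromide | COc1cc(OCc2ccccc2)cc([Mg]Br)c1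
A3 | alternative 1 | (2R)-1-[3-(benzyloxy)-5-methoxyphenyl]tridecan-2-ol | CCCCCCCCCCC[C@H](Cc1cc(OCc2ccccc2)cc(OC)c1)O
A4 | alternative 2 | rac-3-(2-hydroxytridecyl)-5-methoxyphenol | CCCCCCCCCCCC(O)Cc1cc(O)cc(OC)c1
A5 | alternative 3 | (3E,6R)-6-[(tert-butyldimethylsilyl)oxy]heptadec-3-en-2-one | CCCCCCCCCCC[C@H](C/C=C/C(C)=O)O[Si](C)(C)C(C)(C)C
A6 | alternative 3 | 5-[(2R)-2-[(tert-butyldimethylsilyl)oxy]tridecyl]cyclohexane-1,3-dione | CCCCCCCCCCC[C@H](CC1CC(=O)CC(=O)C1)O[Si](C)(C)C(C)(C)C
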